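With the ring numbered C5 (isopropenyl C4/C3/C15), C6 (OH), C7 (carbinol C11 with C12, C13), C8, C9 and C10 (methyl C14, vinyl C1–C2), the route rests on cutting the C5–C6 bond. The trans-2-isopropenylcyclohexanol unit at C5/C6 is the adduct of an intramolecular carbonyl-ene reaction. One Lewis acid-mediated step closes the only ring, creates C5 and C6 and turns a prenyl-type alkene into the isopropenyl group. Its precursor is an open-chain (2S,5S)-7-methyloct-6-enal that already carries C7, bearing the silyl- and acetonide-protected triol carbon, and the methyl/vinyl quaternary centre C10.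

Key step: step 12

Remark on numbering: the atom labels C1–C15 defined above are kept for all open-chain intermediates.

Remark on the structures: the aldehyde that maps onto the target is the (2S,5S) isomer 20 and its cyclisation product is (1R,2S,3S,6R)-21 (C5 S, C6 R, C7 R, C10 S). C7 is S in the aldehyde and R in the ring only because the substituent priorities change.

Remark on the design of the precursor: the C11 hydroxyl is silylated before the aldehyde exists, so retro-aldol cleavage is excluded. All oxygen protecting groups fall together in step 13, so any silyl or ketal migration onto the new C6 hydroxyl during step 12 is harmless. The prenyl-type alkene is delivered intact in step 4, so no olefination next to the quaternary centre is needed.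

Assumption: in step 4 the antipode of the chiral imidazolinium salt (both are accessible from (R,R)- or (S,S)-1,2-diphenylethylenediamine) is chosen so that C10 is formed S.

Step 1
Reactants: 1 hex-5-yn-1-ol
Product: 2 tert-butyl(hex-5-yn-1-yloxy)dimethylsilane
Conditions: TBSCl, imidazole, DMF, 0 °C to rt
Reagents that add atoms: tert-butyldimethylsilyl chloride, CC(C)(C)[Si](C)(C)Cl
Why: Silyl ether formation masks the primary hydroxyl (the future C6) so that it survives Me3Al, n-BuLi and the alkenylaluminium reagent of steps 2 to 4.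

Step 2
Reactants: 2 tert-butyl(hex-5-yn-1-yloxy)dimethylsilane
Product: 5 (2E)-7-{[tert-butyl(dimethyl)silyl]oxy}-3-methylhept-2-en-1-ol, via alkenyldimethylalane 3 (not isolated), via lithium alkenylalanate 4 (not isolated)
Conditions: Me3Al, Cp2ZrCl2 (cat.), CH2Cl2, 0 °C to rt; volatiles removed; n-BuLi, THF–hexane, −78 to 0 °C; (CH2O)n, rt; aq. potassium sodium tartrate
Reagents that add atoms: trimethylaluminium, C[Al](C)C; formaldehyde (as paraformaldehyde), C=O
Why: Zirconium-catalysed syn-carboalumination of the terminal alkyne (Negishi carboalumination) puts the new methyl group on the internal carbon and aluminium on the terminus, and hydroxymethylation of the derived alanate with formaldehyde occurs with retention, so the (E)-trisubstituted allylic alcohol should form as one geometric isomer.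

Step 3
Reactants: 5 (2E)-7-{[tert-butyl(dimethyl)silyl]oxy}-3-methylhept-2-en-1-ol
Product: 6 (2E)-7-{[tert-butyl(dimethyl)silyl]oxy}-3-methylhept-2-en-1-yl diethyl phosphate
Conditions: ClP(O)(OEt)2, Et3N, DMAP (cat.), CH2Cl2, 0 °C
Reagents that add atoms: diethyl chlorophosphate, CCOP(=O)(Cl)OCC
Why: Esterification of the primary allylic alcohol with ClP(O)(OEt)2 (phosphorylation) installs the leaving group required for allylic substitution without touching the alkene geometry.

Step 4
Reactants: 6 (2E)-7-{[tert-butyl(dimethyl)silyl]oxy}-3-methylhept-2-en-1-yl diethyl phosphate; 7 (2-methylprop-1-en-1-yl)magnesium bromide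
Product: 9 tert-butyl{[(5S)-5-ethenyl-5,7-dimethyloct-6-en-1-yl]oxy}dimethylsilane, via alkenyldiisobutylalane 8 (not isolated)
Conditions: i-Bu2AlCl, THF, 0 °C (7 to 8); then 6, CuCl2·2H2O (cat.), chiral imidazolinium sulfonate built on a 4,5-diphenylimidazolinium core (bidentate NHC precursor, cat.), THF, −15 °C
Reagents that add atoms: none
Why: Copper-catalysed enantioselective allylic substitution (SN2′) of an (E)-3,3-disubstituted allylic phosphate with an alkenylaluminium reagent is an established way to methyl-, vinyl- and alkenyl-bearing quaternary carbons: the alkenyl group is transferred in preference to isobutyl, attack at the substituted terminus creates C10 and turns the allyl backbone into the C1=C2 vinyl group, and the chiral sulfonate-NHC–copper complex selects the alkene face that gives (S)-C10.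

Step 5
Reactants: 9 tert-butyl{[(5S)-5-ethenyl-5,7-dimethyloct-6-en-1-yl]oxy}dimethylsilane
Product: 10 (5S)-5-ethenyl-5,7-dimethyloct-6-en-1-ol
Conditions: Bu4NF, THF, 0 °C to rt
Reagents that add atoms: none
Why: Fluoride-induced desilylation cleaves only the Si–O bond, leaving the skipped diene and the quaternary centre untouched.

Step 6
Reactants: 10 (5S)-5-ethenyl-5,7-dimethyloct-6-en-1-ol
Product: 11 (5S)-5-ethenyl-5,7-dimethyloct-6-enoic acid
Conditions: TEMPO (cat.), PhI(OAc)2, MeCN–H2O, rt
Reagents that add atoms: water, O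
Why: Nitroxyl-catalysed oxidation with PhI(OAc)2 in aqueous acetonitrile takes the primary alcohol through the aldehyde hydrate to the carboxylic acid under near-neutral conditions that spare both alkenes.

Step 7
Reactants: 11 (5S)-5-ethenyl-5,7-dimethyloct-6-enoic acid; 12 (4R)-4-benzyl-1,3-oxazolidin-2-one
Product: 14 (4R)-4-benzyl-3-[(5S)-5-ethenyl-5,7-dimethyloct-6-enoyl]-1,3-oxazolidin-2-one, via mixed pivalic anhydride 13 (not isolated)
Conditions: t-BuCOCl, Et3N, THF, −20 °C; then 12, LiCl, −20 °C to rt
Reagents that add atoms: none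
Why: N-Acylation of the oxazolidinone through the mixed pivalic anhydride with LiCl/Et3N activation is the standard way to attach the auxiliary, the nucleophile attacking the less hindered carbonyl of the anhydride.

Step 8
Reactants: 14 (4R)-4-benzyl-3-[(5S)-5-ethenyl-5,7-dimethyloct-6-enoyl]-1,3-oxazolidin-2-one; 15 2,2-dimethyl-1,3-dioxan-5-one
Product: 17 (4R)-4-benzyl-3-[(2S,5S)-5-ethenyl-2-(5-hydroxy-2,2-dimethyl-1,3-dioxan-5-yl)-5,7-dimethyloct-6-enoyl]-1,3-oxazolidin-2-one, via lithium Z-enolate 16 (not isolated)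
Conditions: LiN(i-Pr)2, THF, −78 °C; then 15, −78 °C; AcOH quench at −78 °C
Reagents that add atoms: none
Why: Aldol addition of the chelated lithium (Z)-enolate of a chiral N-acyloxazolidinone to an electron-poor α,α′-dialkoxy ketone: the ketone approaches the enolate face opposite the (4R)-benzyl group, which sets C7 as S, and since 15 is symmetric no second stereocentre arises, while the low temperature and cold acidic quench suppress proton transfer and retro-aldol cleavage.

Step 9
Reactants: 17 (4R)-4-benzyl-3-[(2S,5S)-5-ethenyl-2-(5-hydroxy-2,2-dimethyl-1,3-dioxan-5-yl)-5,7-dimethyloct-6-enoyl]-1,3-oxazolidin-2-one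
Product: 18 (4R)-4-benzyl-3-[(2S,5S)-2-{2,2-dimethyl-5-[(triethylsilyl)oxy]-1,3-dioxan-5-yl}-5-ethenyl-5,7-dimethyloct-6-enoyl]-1,3-oxazolidin-2-one
Conditions: Et3SiOTf, 2,6-lutidine, CH2Cl2, −78 to 0 °C
Reagents that add atoms: triethylsilyl trifluoromethanesulfonate, CC[Si](CC)(CC)OS(=O)(=O)C(F)(F)F
Why: Silylation of the hindered tertiary hydroxyl with the silyl triflate and 2,6-lutidine removes the retro-aldol pathway for all later intermediates and does not affect the ketal or the imide.

Step 10
Reactants: 18 (4R)-4-benzyl-3-[(2S,5S)-2-{2,2-dimethyl-5-[(triethylsilyl)oxy]-1,3-dioxan-5-yl}-5-ethenyl-5,7-dimethyloct-6-enoyl]-1,3-oxazolidin-2-one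
Product: 19 (2R,5S)-2-{2,2-dimethyl-5-[(triethylsilyl)oxy]-1,3-dioxan-5-yl}-5-ethenyl-5,7-dimethyloct-6-en-1-ol
Conditions: LiBH4, MeOH (1 equiv), THF, 0 °C
Reagents that add atoms: none
Why: Hydride reduction of the exocyclic imide carbonyl with LiBH4 (reductive auxiliary removal) gives the primary alcohol without touching C7 and releases the auxiliary 12 for reuse.

Step 11
Reactants: 19 (2R,5S)-2-{2,2-dimethyl-5-[(triethylsilyl)oxy]-1,3-dioxan-5-yl}-5-ethenyl-5,7-dimethyloct-6-en-1-ol
Product: 20 (2S,5S)-2-{2,2-dimethyl-5-[(triethylsilyl)oxy]-1,3-dioxan-5-yl}-5-ethenyl-5,7-dimethyloct-6-enal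
Conditions: Dess–Martin periodinane, pyridine, CH2Cl2, 0 °C
Reagents that add atoms: none
Why: Dess–Martin oxidation buffered with pyridine converts the primary alcohol into the α-branched aldehyde under non-basic, non-acidic conditions, so C7 should not epimerise and the silyl ether and ketal stay in place.

Step 12
Reactants: 20 (2S,5S)-2-{2,2-dimethyl-5-[(triethylsilyl)oxy]-1,3-dioxan-5-yl}-5-ethenyl-5,7-dimethyloct-6-enal
Product: 21 (1R,2S,3S,6R)-6-{2,2-dimethyl-5-[(triethylsilyl)oxy]-1,3-dioxan-5-yl}-3-ethenyl-3-methyl-2-(prop-1-en-2-yl)cyclohexan-1-ol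
Conditions: Me2AlCl (1.5 equiv), CH2Cl2, −78 to −40 °C; aq. potassium sodium tartrate
Reagents that add atoms: none
Why: Me2AlCl binds the aldehyde oxygen and the C5=C4 alkene attacks C6 through a chair-like six-membered transition state while a hydrogen of a C4 methyl group passes to oxygen (concerted, asynchronous carbonyl-ene reaction), so the C5–C6 bond, the C6 hydroxyl and the C4=C3 double bond of the isopropenyl group arise together. The closest known reaction is the Lewis acid-promoted cyclisation of 7-methyloct-6-enals, as in citronellal to isopulegol. The cyclohexane closes in a 6-exo mode with respect to the carbonyl, with both the C=O and the reacting alkene exocyclic to the forming ring, and closure is helped by the quaternary C10 next to the alkene. C6 (R) and C5 (S) are set by the chair in which the bulky dioxanyl group on C7 is equatorial, the C10 methyl axial and the C10 vinyl equatorial: the complexed carbonyl oxygen and the isopropylidene unit then both sit equatorial and trans, the alternative axial oxygen being 1,3-diaxial to the C10 methyl. The step needs chemoselectivity for the prenyl-type alkene and survival of the silyl ether and ketal: the trisubstituted alkene is the most nucleophilic π-bond, the vinyl group cannot act as the ene because its allylic carbon C10 carries no hydrogen, and the methylaluminium reagent scavenges protons at low temperature.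

Step 13
Reactants: 21 (1R,2S,3S,6R)-6-{2,2-dimethyl-5-[(triethylsilyl)oxy]-1,3-dioxan-5-yl}-3-ethenyl-3-methyl-2-(prop-1-en-2-yl)cyclohexan-1-ol
Product: 22 2-[(1R,2R,3S,4S)-4-ethenyl-2-hydroxy-4-methyl-3-(prop-1-en-2-yl)cyclohexyl]propane-1,2,3-triol
Conditions: p-TsOH·H2O (cat.), MeOH, rt
Reagents that add atoms: none
Why: Acid-catalysed methanolysis (transketalisation of the acetonide and solvolysis of the silyl ether) frees all four hydroxyls in one operation without involving any stereocentre.

Step 14
Reactants: 22 2-[(1R,2R,3S,4S)-4-ethenyl-2-hydroxy-4-methyl-3-(prop-1-en-2-yl)cyclohexyl]propane-1,2,3-triol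
Product: 23 2-[(1R,2R,3S,4S)-4-ethenyl-2-hydroxy-4-methyl-3-(prop-1-en-2-yl)cyclohexyl]-2-hydroxypropane-1,3-diyl diacetate
Conditions: AcCl (2.1 equiv), 2,4,6-collidine, CH2Cl2, −78 °C
Reagents that add atoms: acetyl chloride, CC(=O)Cl
Why: Kinetically controlled O-acylation with AcCl and the hindered base 2,4,6-collidine at low temperature discriminates by steric access, so the two primary hydroxyls are esterified while the flanked secondary C6 hydroxyl and the tertiary C11 hydroxyl stay free.

Compound list
1 | hex-5-yn-1-ol | C#CCCCCO | starting material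
2 | tert-butyl(hex-5-yn-1-yloxy)dimethylsilane | C#CCCCCO[Si](C)(C)C(C)(C)C | intermediate
3 | [(1E)-6-{[tert-butyl(dimethyl)silyl]oxy}-2-methylhex-1-en-1-yl]dimethylalumane | C[Al](C)/C=C(\C)CCCCO[Si](C)(C)C(C)(C)C | intermediate
4 | lithium butyl[(1E)-6-{[tert-butyl(dimethyl)silyl]oxy}-2-methylhex-1-en-1-yl]dimethylaluminate | [Li+].CCCC[Al-](C)(C)/C=C(\C)CCCCO[Si](C)(C)C(C)(C)C | intermediate
5 | (2E)-7-{[tert-butyl(dimethyl)silyl]oxy}-3-methylhept-2-en-1-ol | OC/C=C(\C)CCCCO[Si](C)(C)C(C)(C)C | intermediate
6 | (2E)-7-{[tert-butyl(dimethyl)silyl]oxy}-3-methylhept-2-en-1-yl diethyl phosphate | CCOP(=O)(OCC)OC/C=C(\C)CCCCO[Si](C)(C)C(C)(C)C | intermediate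
7 | (2-methylprop-1-en-1-yl)magnesium bromide | CC(C)=C[Mg]Br | starting material
8 | bis(2-methylpropyl)(2-methylprop-1-en-1-yl)alumane | CC(C)C[Al](CC(C)C)C=C(C)C | intermediate
9 | tert-butyl{[(5S)-5-ethenyl-5,7-dimethyloct-6-en-1-yl]oxy}dimethylsilane | CC(C)=C[C@](C)(C=C)CCCCO[Si](C)(C)C(C)(C)C | intermediate
10 | (5S)-5-ethenyl-5,7-dimethyloct-6-en-1-ol | CC(C)=C[C@](C)(C=C)CCCCO | intermediate
11 | (5S)-5-ethenyl-5,7-dimethyloct-6-enoic acid | CC(C)=C[C@](C)(C=C)CCCC(=O)O | intermediate
12 | (4R)-4-benzyl-1,3-oxazolidin-2-one | O=C1N[C@H](Cc2ccccc2)CO1 | starting material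
13 | (5S)-5-ethenyl-5,7-dimethyloct-6-enoic 2,2-dimethylpropanoic anhydride | CC(C)=C[C@](C)(C=C)CCCC(=O)OC(=O)C(C)(C)C | intermediate
14 | (4R)-4-benzyl-3-[(5S)-5-ethenyl-5,7-dimethyloct-6-enoyl]-1,3-oxazolidin-2-one | CC(C)=C[C@](C)(C=C)CCCC(=O)N1[C@H](Cc2ccccc2)COC1=O | intermediate
15 | 2,2-dimethyl-1,3-dioxan-5-one | CC1(C)OCC(=O)CO1 | starting material
16 | lithium (1Z,5S)-1-[(4R)-4-benzyl-2-oxo-1,3-oxazolidin-3-yl]-5-ethenyl-5,7-dimethylocta-1,6-dien-1-olate | CC(C)=C[C@](C)(C=C)CC/C=C(\O[Li])N1[C@H](Cc2ccccc2)COC1=O | intermediate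
17 | (4R)-4-benzyl-3-[(2S,5S)-5-ethenyl-2-(5-hydroxy-2,2-dimethyl-1,3-dioxan-5-yl)-5,7-dimethyloct-6-enoyl]-1,3-oxazolidin-2-one | CC(C)=C[C@](C)(C=C)CC[C@@H](C1(O)COC(C)(C)OC1)C(=O)N1[C@H](Cc2ccccc2)COC1=O | intermediate
18 | (4R)-4-benzyl-3-[(2S,5S)-2-{2,2-dimethyl-5-[(triethylsilyl)oxy]-1,3-dioxan-5-yl}-5-ethenyl-5,7-dimethyloct-6-enoyl]-1,3-oxazolidin-2-one | CC(C)=C[C@](C)(C=C)CC[C@@H](C1(O[Si](CC)(CC)CC)COC(C)(C)OC1)C(=O)N1[C@H](Cc2ccccc2)COC1=O | intermediate
19 | (2R,5S)-2-{2,2-dimethyl-5-[(triethylsilyl)oxy]-1,3-dioxan-5-yl}-5-ethenyl-5,7-dimethyloct-6-en-1-ol | CC(C)=C[C@](C)(C=C)CC[C@@H](C1(O[Si](CC)(CC)CC)COC(C)(C)OC1)CO | intermediate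
20 | (2S,5S)-2-{2,2-dimethyl-5-[(triethylsilyl)oxy]-1,3-dioxan-5-yl}-5-ethenyl-5,7-dimethyloct-6-enal | CC(C)=C[C@](C)(C=C)CC[C@@H](C1(O[Si](CC)(CC)CC)COC(C)(C)OC1)C=O | intermediate
21 | (1R,2S,3S,6R)-6-{2,2-dimethyl-5-[(triethylsilyl)oxy]-1,3-dioxan-5-yl}-3-ethenyl-3-methyl-2-(prop-1-en-2-yl)cyclohexan-1-ol | C=C[C@]1(C)CC[C@@H](C2(O[Si](CC)(CC)CC)COC(C)(C)OC2)[C@H](O)[C@H]1C(=C)C | intermediate
22 | 2-[(1R,2R,3S,4S)-4-ethenyl-2-hydroxy-4-methyl-3-(prop-1-en-2-yl)cyclohexyl]propane-1,2,3-triol | C=C[C@]1(C)CC[C@@H](C(O)(CO)CO)[C@H](O)[C@H]1C(=C)C | intermediate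
23 | 2-[(1R,2R,3S,4S)-4-ethenyl-2-hydroxy-4-methyl-3-(prop-1-en-2-yl)cyclohexyl]-2-hydroxypropane-1,3-diyl diacetate | C=C[C@]1(C)CC[C@@H](C(O)(COC(C)=O)COC(C)=O)[C@H](O)[C@H]1C(=C)C | target

Total step count: 14. Longest linear sequence: 14 steps, from 1 to 23; 7, 12 and 15 are purchased and enter in steps 4, 7 and 8.

Steps most likely to fail

Step 12. The Lewis acid may engage the ketal and silyl ether oxygens instead of the aldehyde, which would lead to loss of protecting groups or a sluggish closure, or the carbonyl face may be poorly controlled. The fallback forms the same C5–C6 bond by an intramolecular Nozaki–Hiyama allylation under neutral conditions. It sets out from alcohol 19. Allylic oxidation of the (E)-methyl group of the trisubstituted alkene with SeO2 (cat.) and t-BuOOH in CH2Cl2 should give the (E)-allylic diol F1. Corey–Kim chlorination (N-chlorosuccinimide, Me2S, CH2Cl2, −20 °C) converts only the allylic hydroxyl and gives the allylic chloride F2. Dess–Martin oxidation with pyridine gives the chloro aldehyde F3. CrCl2 in THF then generates an allylchromium species that adds to the aldehyde through its γ-carbon C5 with allylic transposition, which produces the isopropenyl group. The chair-like transition state with the C7 substituent equatorial is expected to give the same trans arrangement at C5/C6. The route is rejoined at cyclohexanol 21.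

Step 4. Enantiofacial control may be incomplete, and direct substitution without allylic transposition or transfer of an isobutyl group may compete. The fallback builds C10 by stereospecific chirality transfer from an epoxide. It sets out from allylic alcohol 5. Sharpless epoxidation (Ti(OiPr)4, L-(+)-diethyl tartrate, t-BuOOH, 4 Å molecular sieves, CH2Cl2, −20 °C) should give the (2S,3S)-epoxy alcohol F4, and Et3SiCl with imidazole gives the epoxy triethylsilyl ether F5. Methylaluminium bis(4-bromo-2,6-di-tert-butylphenoxide), MeAl(OC6H2-4-Br-2,6-t-Bu2)2, in CH2Cl2 at −78 °C opens the epoxide at the tertiary carbon while the silyloxymethyl group shifts anti to the departing oxygen, which gives the (2S)-β-silyloxy aldehyde F6 with the quaternary centre in place. Wittig reaction with the ylide from isopropyltriphenylphosphonium iodide and n-BuLi gives the isobutenyl bis-silyl ether F7. PPTS in MeOH at 0 °C removes the triethylsilyl group selectively to give the neopentyl alcohol F8, and Dess–Martin oxidation gives the α-quaternary aldehyde F9. Wittig methylenation (Ph3PCH3Br, KOt-Bu, THF) installs the vinyl group and rejoins the route at silyl ether 9.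

Step 8. Proton transfer from the enolisable ketone to the enolate, retro-aldol cleavage on work-up or incomplete facial control may lower conversion or selectivity. The fallback generates the enolate reductively (Reformatsky-type aldol with SmI2). It sets out from imide 14. Bromination of the boron enolate (Bu2BOTf, i-Pr2NEt, CH2Cl2, −78 °C; then N-bromosuccinimide) gives the α-bromo imide F10. SmI2 in THF at −78 °C in the presence of ketone 15 forms a chelated samarium enolate under non-basic conditions, which should add to the ketone from the face opposite the benzyl group. The route is rejoined at aldol 17.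

Further compounds
F1 | step 12 | (2E,4S,7R)-7-{2,2-dimethyl-5-[(triethylsilyl)oxy]-1,3-dioxan-5-yl}-4-ethenyl-2,4-dimethyloct-2-ene-1,8-diol | OC/C(C)=C/[C@](C)(C=C)CC[C@@H](C1(O[Si](CC)(CC)CC)COC(C)(C)OC1)CO
F2 | step 12 | (2R,5S,6E)-8-chloro-2-{2,2-dimethyl-5-[(triethylsilyl)oxy]-1,3-dioxan-5-yl}-5-ethenyl-5,7-dimethyloct-6-en-1-ol | ClC/C(C)=C/[C@](C)(C=C)CC[C@@H](C1(O[Si](CC)(CC)CC)COC(C)(C)OC1)CO
F3 | step 12 | (2S,5S,6E)-8-chloro-2-{2,2-dimethyl-5-[(triethylsilyl)oxy]-1,3-dioxan-5-yl}-5-ethenyl-5,7-dimethyloct-6-enal | ClC/C(C)=C/[C@](C)(C=C)CC[C@@H](C1(O[Si](CC)(CC)CC)COC(C)(C)OC1)C=O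
F4 | step 4 | [(2S,3S)-3-(4-{[tert-butyl(dimethyl)silyl]oxy}butyl)-3-methyloxiran-2-yl]methanol | OC[C@@H]1O[C@@]1(C)CCCCO[Si](C)(C)C(C)(C)C
F5 | step 4 | tert-butyl(dimethyl)[4-((2S,3S)-2-methyl-3-{[(triethylsilyl)oxy]methyl}oxiran-2-yl)butoxy]silane | CC[Si](CC)(CC)OC[C@@H]1O[C@@]1(C)CCCCO[Si](C)(C)C(C)(C)C
F6 | step 4 | (2S)-6-{[tert-butyl(dimethyl)silyl]oxy}-2-methyl-2-{[(triethylsilyl)oxy]methyl}hexanal | O=C[C@](C)(CO[Si](CC)(CC)CC)CCCCO[Si](C)(C)C(C)(C)C
F7 | step 4 | tert-butyl{[(5R)-5,7-dimethyl-5-{[(triethylsilyl)oxy]methyl}oct-6-en-1-yl]oxy}dimethylsilane | CC(C)=C[C@](C)(CO[Si](CC)(CC)CC)CCCCO[Si](C)(C)C(C)(C)C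
F8 | step 4 | (2R)-2-(4-{[tert-butyl(dimethyl)silyl]oxy}butyl)-2,4-dimethylpent-3-en-1-ol | CC(C)=C[C@](C)(CO)CCCCO[Si](C)(C)C(C)(C)C
F9 | step 4 | (2R)-2-(4-{[tert-butyl(dimethyl)silyl]oxy}butyl)-2,4-dimethylpent-3-enal | CC(C)=C[C@](C)(C=O)CCCCO[Si](C)(C)C(C)(C)C
F10 | step 8 | (4R)-4-benzyl-3-[(2R,5S)-2-bromo-5-ethenyl-5,7-dimethyloct-6-enoyl]-1,3-oxazolidin-2-one | CC(C)=C[C@](C)(C=C)CC[C@@H](Br)C(=O)N1[C@H](Cc2ccccc2)COC1=O
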